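**Plan**

- Retrosynthesis: the benzyl ethers come off last and the C3–C4 single bond is traced back to a 4-aryl-2H-chromene. The upper pyran ring is then cut at O1–C2 and C2–C3, giving 4-benzyloxybenzaldehyde and a 2-(1-arylvinyl)phenol. Finally the bond from the vinyl carbon to C8 of epicatechin is cut, giving an 8-lithio epicatechin and an acetophenone.
- Enabling feature: C2 of the upper flavan is bonded to O1 and to the 4-hydroxyphenyl ring, so it sits at the aldehyde oxidation level. C3 and C4 are the two carbons of a former 1,1-diarylethylene C=C whose aryl groups at C4 are the resorcinol-derived ring (C4a–C8a) and ring A of epicatechin (through C8).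
- Forward: epicatechin is benzylated, brominated at C8 and lithiated, then added to 2-allyloxy-4-benzyloxyacetophenone. Dehydration and deallylation give the vinylphenol, the Prins-type condensation closes the upper pyran ring, and one hydrogenation finishes the synthesis.
- Stereochemistry: C2 and C3 of the lower unit are carried unchanged from (−)-epicatechin. The upper C2 is set by the chiral acid in the ring closure. The upper C4 is set by hydrogen delivery anti to the C2 aryl group (2,4-cis).

Key step: step 9

Assumption: one antipode of the acid catalyst is taken to favour the 2S chromene; whichever does so is used, and nothing else in the route depends on that choice.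

**Route**

Step 1
Reactants: 1 (−)-epicatechin
Product: 2 5,7,3',4'-tetra-O-benzyl-(−)-epicatechin
Conditions: BnBr (4.2 equiv), K2CO3, DMF, −10 °C to rt, Ar
Reagents that add atoms: benzyl bromide, BrCc1ccccc1
Why: Williamson etherification in which K2CO3 deprotonates only the four phenols and leaves the secondary alcohol, the mild base at or below room temperature sparing the C2 stereocentre.

Step 2
Reactants: 2 5,7,3',4'-tetra-O-benzyl-(−)-epicatechin
Product: 3 8-bromo-5,7,3',4'-tetra-O-benzylepicatechin
Conditions: NBS (1.0 equiv), CH2Cl2, −78 °C to rt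
Reagents that add atoms: N-bromosuccinimide, O=C1CCC(=O)N1Br
Why: Electrophilic aromatic bromination of the trialkoxy ring A, which for tetra-O-benzyl flavan-3-ols with a free 3-hydroxyl is known to take place at C8 and not at C6.

Step 3
Reactants: 3 8-bromo-5,7,3',4'-tetra-O-benzylepicatechin
Product: 4 8-bromo-3,5,7,3',4'-penta-O-benzylepicatechin
Conditions: NaH, BnBr, Bu4NI (cat.), THF/DMF, 0 °C to rt
Reagents that add atoms: benzyl bromide, BrCc1ccccc1
Why: Williamson etherification of the secondary alkoxide, which removes the only acidic proton before the lithiation and gives a group that leaves in the final hydrogenolysis; the aryl bromide and both stereocentres are inert to these conditions.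

Step 4
Reactants: 5 2,4-dihydroxyacetophenone
Product: 6 4-benzyloxy-2-hydroxyacetophenone
Conditions: BnBr (1.05 equiv), K2CO3, acetone, reflux
Reagents that add atoms: benzyl bromide, BrCc1ccccc1
Why: Williamson etherification that is selective for the 4-hydroxyl because the 2-hydroxyl is held in a hydrogen bond to the ketone and is far less nucleophilic.

Step 5
Reactants: 6 4-benzyloxy-2-hydroxyacetophenone
Product: 7 2-allyloxy-4-benzyloxyacetophenone
Conditions: allyl bromide, K2CO3, DMF, 60 °C
Reagents that add atoms: allyl bromide, C=CCBr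
Why: Williamson allylation of the remaining hydrogen-bonded phenol under slightly more forcing conditions; an allyl ether is chosen because its later removal by zerovalent palladium needs no acid and sets free no aldehyde that could itself condense with the vinylphenol, as formaldehyde from an acetal-type group would.

Step 6
Reactants: 4 8-bromo-3,5,7,3',4'-penta-O-benzylepicatechin; 7 2-allyloxy-4-benzyloxyacetophenone
Product: 9 1-(2-allyloxy-4-benzyloxyphenyl)-1-(3,5,7,3',4'-penta-O-benzylepicatechin-8-yl)ethanol, via 8-lithio-penta-O-benzylepicatechin 8 (not isolated)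
Conditions: n-BuLi (1.05 equiv), THF, −78 °C; then 7 (1.2 equiv), −78 to −30 °C; H2O quench
Reagents that add atoms: none
Why: Bromine–lithium exchange followed by 1,2-addition of the aryllithium to the ketone, helped by chelation of lithium by the ortho alkoxy groups; the neutral water quench protects the acid-labile carbinol, whose new stereocentre forms without control and is erased in step 7.

Step 7
Reactants: 9 1-(2-allyloxy-4-benzyloxyphenyl)-1-(3,5,7,3',4'-penta-O-benzylepicatechin-8-yl)ethanol
Product: 10 8-[1-(2-allyloxy-4-benzyloxyphenyl)vinyl]-3,5,7,3',4'-penta-O-benzylepicatechin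
Conditions: p-toluenesulfonic acid monohydrate (2 mol%), 4 Å MS, toluene, 40 °C
Reagents that add atoms: none
Why: E1 dehydration of a tertiary, doubly benzylic alcohol through a cation stabilised by two oxygenated aryl rings; only the methyl group carries β-hydrogens, so the 1,1-diarylethylene is the only alkene that can form.

Step 8
Reactants: 10 8-[1-(2-allyloxy-4-benzyloxyphenyl)vinyl]-3,5,7,3',4'-penta-O-benzylepicatechin
Product: 11 5-benzyloxy-2-[1-(3,5,7,3',4'-penta-O-benzylepicatechin-8-yl)vinyl]phenol
Conditions: Pd(PPh3)4 (5 mol%), morpholine (5 equiv), THF, rt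
Reagents that add atoms: none
Why: Tsuji–Trost-type deallylation in which zerovalent palladium ionises the aryl allyl ether to a π-allyl complex and the phenoxide, and morpholine captures the allyl group; benzyl ethers and the diarylethylene are untouched under these neutral conditions.

Step 9
Reactants: 11 5-benzyloxy-2-[1-(3,5,7,3',4'-penta-O-benzylepicatechin-8-yl)vinyl]phenol; 12 4-benzyloxybenzaldehyde
Product: 14 (2S)-7-benzyloxy-2-(4-benzyloxyphenyl)-4-(3,5,7,3',4'-penta-O-benzylepicatechin-8-yl)-2H-chromene, via aryl hemiacetal 13 (not isolated)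
Conditions: 12 (1.5 equiv), imidodiphosphorimidate acid HN[P(=NSO2CF3)(O2Ar*)]2 with O2Ar* = 3,3'-bis[3,5-bis(trifluoromethyl)phenyl]-1,1'-binaphthyl-2,2'-dioxy (5 mol%, of the handedness that delivers the 2S chromene), 5 Å MS, toluene/CH2Cl2, −60 °C, dark; Et3N quench at −60 °C; product used at once
Reagents that add atoms: none
Why: Proposed new method: the phenol of 11 and aldehyde 12 form hemiacetal 13 (O1–C2), which the acid ionises to an O-aryl oxocarbenium ion held as a contact ion pair inside the chiral anion; the terminal CH2 of the 1,1-diarylethylene attacks the oxocarbenium carbon to form C2–C3, and the resulting C4 cation, stabilised by the 7-benzyloxy-substituted ring and by ring A of the epicatechin unit, gives up a C3 proton to the anion, forming the C3=C4 bond and returning the acid. The closest known reaction types are imidodiphosphorimidate-catalysed asymmetric Prins cyclisations of homoallylic alcohols with aldehydes, acid-mediated condensations of 2-alkenylphenols with aldehydes to 2H-chromenes, and chiral N-triflylphosphoramide-catalysed closures of o-hydroxyaryl allyl cations to 2,4-diaryl-2H-chromenes, the last showing that such chromenes can survive a chiral acid at low temperature. The pyran ring closes in a 6-endo mode with respect to the alkene, the O1=C2 unit of the oxocarbenium ion also lying inside the new ring. C2 is the only new stereocentre and its configuration is decided by the chiral anion, which leaves one face of the oxocarbenium carbon open to the tethered alkene; the remote epicatechin stereocentres should bias it little, and because they are present the minor C2 epimer is a diastereomer that should be separable. The step needs face selectivity at C2 and chemoselectivity for the alkene over Friedel–Crafts attack at the free C6 of ring A and over re-ionisation of the allylic, doubly benzylic C2–O1 bond of the product; the six-membered intramolecular delivery, the high nucleophilicity of the dioxygenated diarylethylene, the low temperature, the apolar medium and the cold amine quench are meant to secure these.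

Step 10
Reactants: 14 (2S)-7-benzyloxy-2-(4-benzyloxyphenyl)-4-(3,5,7,3',4'-penta-O-benzylepicatechin-8-yl)-2H-chromene
Product: 15 (2S,4S)-4',7-dihydroxyflavan-(4→8)-(−)-epicatechin
Conditions: H2 (3 atm), Pd(OH)2/C, THF/MeOH (1:1), rt; filtration under Ar
Reagents that add atoms: none
Why: Heterogeneous hydrogenation adds H2 syn to the C3=C4 bond from the face anti to the C2 aryl group, which places the C4 aryl group cis to it (4S) as is known for flav-3-enes, and the same catalyst removes all seven benzyl ethers by hydrogenolysis.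

**Compound list**

1 | (−)-epicatechin, (2R,3R) | Oc1cc(O)c2c(c1)O[C@H](c1ccc(O)c(O)c1)[C@H](O)C2 | starting material
2 | 5,7,3',4'-tetra-O-benzyl-(−)-epicatechin | c1ccccc1COc1cc(OCc3ccccc3)c2c(c1)O[C@H](c1ccc(OCc3ccccc3)c(OCc3ccccc3)c1)[C@H](O)C2 | intermediate
3 | 8-bromo-5,7,3',4'-tetra-O-benzylepicatechin | Brc1c(OCc2ccccc2)cc(OCc2ccccc2)c2c1O[C@H](c1ccc(OCc3ccccc3)c(OCc3ccccc3)c1)[C@H](O)C2 | intermediate
4 | 8-bromo-3,5,7,3',4'-penta-O-benzylepicatechin | Brc1c(OCc2ccccc2)cc(OCc2ccccc2)c2c1O[C@H](c1ccc(OCc3ccccc3)c(OCc3ccccc3)c1)[C@H](OCc1ccccc1)C2 | intermediate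
5 | 2,4-dihydroxyacetophenone | CC(=O)c1ccc(O)cc1O | starting material
6 | 4-benzyloxy-2-hydroxyacetophenone | CC(=O)c1ccc(OCc2ccccc2)cc1O | intermediate
7 | 2-allyloxy-4-benzyloxyacetophenone | CC(=O)c1ccc(OCc2ccccc2)cc1OCC=C | intermediate
8 | 8-lithio-3,5,7,3',4'-penta-O-benzylepicatechin (formed in the flask) | [Li]c1c(OCc2ccccc2)cc(OCc2ccccc2)c2c1O[C@H](c1ccc(OCc3ccccc3)c(OCc3ccccc3)c1)[C@H](OCc1ccccc1)C2 | intermediate
9 | 1-(2-allyloxy-4-benzyloxyphenyl)-1-(3,5,7,3',4'-penta-O-benzylepicatechin-8-yl)ethanol, both configurations at the carbinol carbon | CC(O)(c1ccc(OCc2ccccc2)cc1OCC=C)c1c(OCc2ccccc2)cc(OCc2ccccc2)c2c1O[C@H](c1ccc(OCc3ccccc3)c(OCc3ccccc3)c1)[C@H](OCc1ccccc1)C2 | intermediate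
10 | 8-[1-(2-allyloxy-4-benzyloxyphenyl)vinyl]-3,5,7,3',4'-penta-O-benzylepicatechin | C=C(c1ccc(OCc2ccccc2)cc1OCC=C)c1c(OCc2ccccc2)cc(OCc2ccccc2)c2c1O[C@H](c1ccc(OCc3ccccc3)c(OCc3ccccc3)c1)[C@H](OCc1ccccc1)C2 | intermediate
11 | 5-benzyloxy-2-[1-(3,5,7,3',4'-penta-O-benzylepicatechin-8-yl)vinyl]phenol | C=C(c1ccc(OCc2ccccc2)cc1O)c1c(OCc2ccccc2)cc(OCc2ccccc2)c2c1O[C@H](c1ccc(OCc3ccccc3)c(OCc3ccccc3)c1)[C@H](OCc1ccccc1)C2 | intermediate
12 | 4-benzyloxybenzaldehyde | O=Cc1ccc(OCc2ccccc2)cc1 | starting material
13 | aryl hemiacetal of 11 and 12 (formed in the flask, both configurations at the hemiacetal carbon) | C=C(c1ccc(OCc2ccccc2)cc1OC(O)c1ccc(OCc2ccccc2)cc1)c1c(OCc2ccccc2)cc(OCc2ccccc2)c2c1O[C@H](c1ccc(OCc3ccccc3)c(OCc3ccccc3)c1)[C@H](OCc1ccccc1)C2 | intermediate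
14 | (2S)-7-benzyloxy-2-(4-benzyloxyphenyl)-4-(3,5,7,3',4'-penta-O-benzylepicatechin-8-yl)-2H-chromene | c1ccccc1COc1ccc([C@@H]2C=C(c3c(OCc4ccccc4)cc(OCc4ccccc4)c4c3O[C@H](c3ccc(OCc5ccccc5)c(OCc5ccccc5)c3)[C@H](OCc3ccccc3)C4)c3ccc(OCc4ccccc4)cc3O2)cc1 | intermediate
15 | (2S,4S)-4',7-dihydroxyflavan-(4→8)-(−)-epicatechin, i.e. (2R,3R)-2-(3,4-dihydroxyphenyl)-8-[(2S,4S)-7-hydroxy-2-(4-hydroxyphenyl)chroman-4-yl]chromane-3,5,7-triol | Oc1ccc([C@@H]2C[C@H](c3c(O)cc(O)c4c3O[C@H](c3ccc(O)c(O)c3)[C@H](O)C4)c3ccc(O)cc3O2)cc1 | target

**Step count**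

Total: 10 steps. Longest linear sequence: 8 steps (1, 2, 3, 6, 7, 8, 9, 10).

**Steps most likely to fail**

1. Step 9. The ion pair may be too loose, or the heavily benzylated substrate too large for the catalyst pocket, so that face selection at C2 is poor. The acid may also re-ionise the allylic C2–O1 bond of the product and scramble C2, or divert the activated aldehyde into Friedel–Crafts alkylation at C6 of ring A. The fallback takes C2 from a known asymmetric conjugate addition and sets out from bromide 4. Commercial 7-hydroxychromone is benzylated (BnBr, K2CO3, acetone) to 7-benzyloxy-4H-chromen-4-one F1. Pd(OCOCF3)2 with a chiral 4-tert-butyl-2-(2-pyridyl)oxazoline ligand, in the enantiomer that gives the 2S ketone, adds 4-benzyloxyphenylboronic acid to F1 to give (2S)-7-benzyloxy-2-(4-benzyloxyphenyl)chroman-4-one F2. Aryllithium 8 is generated from 4 as in step 6 and transmetallated with CeCl3 to suppress enolisation and ring opening of the flavanone. It adds to the C4 ketone of F2 to give (2S)-7-benzyloxy-2-(4-benzyloxyphenyl)-4-(3,5,7,3',4'-penta-O-benzylepicatechin-8-yl)chroman-4-ol F3. Dehydration as in step 7 gives chromene 14, where the route is rejoined before step 10.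

2. Step 6. The hindered, doubly ortho-substituted aryllithium may act as a base and enolise the methyl ketone instead of adding to it, which returns debrominated material and ketone. The fallback builds the carbinol carbon on non-enolisable carbonyl groups and also sets out from bromide 4. Commercial 4-benzyloxy-2-hydroxybenzaldehyde is allylated (allyl bromide, K2CO3, DMF) to 2-allyloxy-4-benzyloxybenzaldehyde F4. Aryllithium 8 from 4 adds to it to give (2-allyloxy-4-benzyloxyphenyl)(3,5,7,3',4'-penta-O-benzylepicatechin-8-yl)methanol F5. MnO2 in CH2Cl2 (or Dess–Martin periodinane) oxidises this to (2-allyloxy-4-benzyloxyphenyl)(3,5,7,3',4'-penta-O-benzylepicatechin-8-yl)methanone F6. MeLi in THF at −78 °C adds to the ketone to give carbinol 9, which re-enters the route at step 7.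

3. Step 10. The allylic, benzylic C2–O1 bond may be cleaved by hydrogenolysis on the palladium surface before the hindered trisubstituted C3=C4 bond is saturated. Saturation may also lag behind debenzylation and expose an oxidation-prone polyphenolic flavene, or hydrogen delivery may not be fully face-selective at C4. The fallback reduces the alkene first by ionic hydrogenation, without a metal surface, and sets out from chromene 14. Et3SiH and CF3CO2H in CH2Cl2 at −40 °C protonate C3 and deliver hydride to the C4 cation anti to the C2 aryl group. This gives (2S,4S)-7-benzyloxy-2-(4-benzyloxyphenyl)-4-(3,5,7,3',4'-penta-O-benzylepicatechin-8-yl)chroman F7. Hydrogenolysis of its benzyl ethers (H2, Pd(OH)2/C, THF/MeOH) then gives target 15.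

**Further compounds**

F1 | step 9 | 7-benzyloxy-4H-chromen-4-one | O=c1ccoc2cc(OCc3ccccc3)ccc12
F2 | step 9 | (2S)-7-benzyloxy-2-(4-benzyloxyphenyl)chroman-4-one | O=C1C[C@@H](c2ccc(OCc3ccccc3)cc2)Oc2cc(OCc3ccccc3)ccc12
F3 | step 9 | (2S)-7-benzyloxy-2-(4-benzyloxyphenyl)-4-(3,5,7,3',4'-penta-O-benzylepicatechin-8-yl)chroman-4-ol, either configuration at C4 | OC1(c2c(OCc3ccccc3)cc(OCc3ccccc3)c3c2O[C@H](c2ccc(OCc4ccccc4)c(OCc4ccccc4)c2)[C@H](OCc2ccccc2)C3)C[C@@H](c2ccc(OCc3ccccc3)cc2)Oc2cc(OCc3ccccc3)ccc12
F4 | step 6 | 2-allyloxy-4-benzyloxybenzaldehyde | O=Cc1ccc(OCc2ccccc2)cc1OCC=C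
F5 | step 6 | (2-allyloxy-4-benzyloxyphenyl)(3,5,7,3',4'-penta-O-benzylepicatechin-8-yl)methanol, either configuration at the carbinol carbon | OC(c1ccc(OCc2ccccc2)cc1OCC=C)c1c(OCc2ccccc2)cc(OCc2ccccc2)c2c1O[C@H](c1ccc(OCc3ccccc3)c(OCc3ccccc3)c1)[C@H](OCc1ccccc1)C2
F6 | step 6 | (2-allyloxy-4-benzyloxyphenyl)(3,5,7,3',4'-penta-O-benzylepicatechin-8-yl)methanone | O=C(c1ccc(OCc2ccccc2)cc1OCC=C)c1c(OCc2ccccc2)cc(OCc2ccccc2)c2c1O[C@H](c1ccc(OCc3ccccc3)c(OCc3ccccc3)c1)[C@H](OCc1ccccc1)C2
F7 | step 10 | (2S,4S)-7-benzyloxy-2-(4-benzyloxyphenyl)-4-(3,5,7,3',4'-penta-O-benzylepicatechin-8-yl)chroman | c1ccccc1COc1ccc([C@@H]2C[C@H](c3c(OCc4ccccc4)cc(OCc4ccccc4)c4c3O[C@H](c3ccc(OCc5ccccc5)c(OCc5ccccc5)c3)[C@H](OCc3ccccc3)C4)c3ccc(OCc4ccccc4)cc3O2)cc1
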